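**Retrosynthetic overview**

1. Target ⇒ desilylation and Yamaguchi esterification of the C9 hydroxyl with (2R,3R)-epoxyangelic acid (from angelic acid by Sharpless epoxidation) ⇒ C9 alcohol carrying the α-methylene lactone ⇒ (E1cB) a tricyclic ether in which O9 is bonded to C13, so that the methylene lactone and the C9–OH are masked together as a tetrahydropyran.
2. The 10-membered ring ⇒ ring-closing metathesis at C3=C4; the Z C1=C10 alkene ⇒ Wittig reaction on a C10 methyl ketone.
3. Key disconnection, C7–C11 and O–C6 ⇒ an open-chain Z-alkenyl malonic acid tethered through O9–C13; Mn(OAc)3-mediated radical 6-exo cyclisation and oxidative lactonisation close the tetrahydropyran and then the γ-lactone in one operation and set C7 and C6 from C8 and C9.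
4. Enabling feature: C11 (on C7) and the oxygen on C9 are 1,3-cis and C13 is the β-carbon of the lactone acrylate, so O9–C13–C11–C7–C8–C9 is a chair tetrahydropyran with C6, O8 and C10 all equatorial; its C13–O9 bond is later cut by β-elimination and every tether atom stays in the target.
5. Ring order: tetrahydropyran and γ-lactone (step 10) → carbocycle (step 13) → tetrahydropyran opened (step 14). The open-chain precursor comes from (R)-glyceraldehyde acetonide (C8 bought), a Z-Wittig reaction, a Felkin–Anh addition (C9) and an oxa-Michael addition to diethyl methylenemalonate.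

Key step: step 10

Remark: locants are germacranolide locants (ring C1–C10; lactone oxygen on C6; C7 ring fusion; C8 carbinol; C9 acyloxy carbon; C11, C12, C13 = lactone α-carbon, carbonyl, methylene; C14 and C15 = methyls on C10 and C4). Step 10 is assumed to give mainly the cis-fused C11 epimer, which is the one drawn; the other epimer converges in step 14.

**Route**

Step 1
Reactants: 1 4-bromo-2-methylbut-1-ene; 2 triphenylphosphine
Product: 3 (3-methylbut-3-en-1-yl)triphenylphosphonium bromide
Conditions: MeCN, 82 °C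
Reagents that add atoms: none
Why: SN2 quaternisation of triphenylphosphine by the primary homoallylic bromide gives the Wittig salt.

Step 2
Reactants: 3 (3-methylbut-3-en-1-yl)triphenylphosphonium bromide; 4 (R)-2,2-dimethyl-1,3-dioxolane-4-carbaldehyde
Product: 6 (4S)-2,2-dimethyl-4-[(1Z)-4-methylpenta-1,4-dien-1-yl]-1,3-dioxolane, via phosphorus ylide 5 (not isolated)
Conditions: NaN(SiMe3)2, THF, −78 °C to 25 °C
Reagents that add atoms: none
Why: Wittig olefination with a non-stabilised ylide under salt-free conditions passes through the cis-oxaphosphetane and should give the Z C6=C7 alkene, while the stereocentre bought with 4 (later C8) is not touched.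

Step 3
Reactants: 6 (4S)-2,2-dimethyl-4-[(1Z)-4-methylpenta-1,4-dien-1-yl]-1,3-dioxolane
Product: 7 (2S,3Z)-6-methylhepta-3,6-diene-1,2-diol
Conditions: AcOH/H2O 4:1, 40 °C
Reagents that add atoms: none
Why: acid-catalysed acetal hydrolysis frees the 1,2-diol without affecting the skipped diene.

Step 4
Reactants: 7 (2S,3Z)-6-methylhepta-3,6-diene-1,2-diol
Product: 8 (2S,3Z)-1,2-bis[(tert-butyldimethylsilyl)oxy]-6-methylhepta-3,6-diene
Conditions: TBSCl, imidazole, DMF, 25 °C
Reagents that add atoms: tert-butyldimethylsilyl chloride CC(C)(C)[Si](C)(C)Cl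
Why: exhaustive silylation of both hydroxyls, so that the secondary (C8) ether remains after step 5.

Step 5
Reactants: 8 (2S,3Z)-1,2-bis[(tert-butyldimethylsilyl)oxy]-6-methylhepta-3,6-diene
Product: 9 (2S,3Z)-2-[(tert-butyldimethylsilyl)oxy]-6-methylhepta-3,6-dien-1-ol
Conditions: HF·pyridine, pyridine, THF, 0 °C
Reagents that add atoms: none
Why: the primary silyl ether is cleaved much faster than the hindered secondary allylic one under buffered fluoride (steric differentiation).

Step 6
Reactants: 9 (2S,3Z)-2-[(tert-butyldimethylsilyl)oxy]-6-methylhepta-3,6-dien-1-ol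
Product: 10 (2S,3Z)-2-[(tert-butyldimethylsilyl)oxy]-6-methylhepta-3,6-dienal
Conditions: Dess–Martin periodinane, pyridine, CH2Cl2, 0 °C; used crude
Reagents that add atoms: none
Why: Dess–Martin oxidation under buffered, non-enolising conditions should give the α-silyloxy aldehyde without moving the Z alkene into conjugation and without loss of configuration.

Step 7
Reactants: 10 (2S,3Z)-2-[(tert-butyldimethylsilyl)oxy]-6-methylhepta-3,6-dienal; 11 ethyl vinyl ether
Product: 13 (3S,4S,5Z)-4-[(tert-butyldimethylsilyl)oxy]-2-ethoxy-8-methylnona-1,5,8-trien-3-ol, via 1-ethoxyvinyllithium 12 (not isolated)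
Conditions: 11, tBuLi, THF, −78 °C to 0 °C; then 10, −78 °C; H2O
Reagents that add atoms: none
Why: 1,2-addition of the acetyl-anion equivalent under Felkin–Anh (polar) control, with the non-chelating silyloxy group anti to the incoming nucleophile, should favour the 8,9-anti alcohol (C9 set from C8); the enol ether masks the C10 methyl ketone.

Step 8
Reactants: 13 (3S,4S,5Z)-4-[(tert-butyldimethylsilyl)oxy]-2-ethoxy-8-methylnona-1,5,8-trien-3-ol; 14 diethyl methylenemalonate
Product: 15 diethyl 2-({[(3S,4S,5Z)-4-[(tert-butyldimethylsilyl)oxy]-2-ethoxy-8-methylnona-1,5,8-trien-3-yl]oxy}methyl)propanedioate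
Conditions: KN(SiMe3)2, THF, −78 °C; then 14, −78 °C; AcOH
Reagents that add atoms: none
Why: oxa-Michael addition of the potassium alkoxide to the highly electrophilic methylenemalonate forms the O9–C13 bond and brings in C11 and both carboxyl carbons, and the low temperature suppresses 1,2-silyl migration.

Step 9
Reactants: 15 diethyl 2-({[(3S,4S,5Z)-4-[(tert-butyldimethylsilyl)oxy]-2-ethoxy-8-methylnona-1,5,8-trien-3-yl]oxy}methyl)propanedioate
Product: 17 2-({[(3S,4S,5Z)-4-[(tert-butyldimethylsilyl)oxy]-8-methyl-2-oxonona-5,8-dien-3-yl]oxy}methyl)propanedioic acid, via dilithium dicarboxylate 16 (not isolated)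
Conditions: LiOH, THF/H2O, 25 °C; then 1 M HCl to pH 2, 0 °C
Reagents that add atoms: lithium hydroxide [Li+].[OH-]; water O
Why: ester saponification followed by acidification, which also hydrolyses the enol ether to the C10 methyl ketone; the malonate enolate is too stabilised to expel the β-alkoxide at 25 °C.

Step 10
Reactants: 17 2-({[(3S,4S,5Z)-4-[(tert-butyldimethylsilyl)oxy]-8-methyl-2-oxonona-5,8-dien-3-yl]oxy}methyl)propanedioic acid
Product: 19 6-acetyl-7-[(tert-butyldimethylsilyl)oxy]-1-(2-methylprop-2-en-1-yl)-3-oxohexahydro-1H-furo[3,4-c]pyran-3a-carboxylic acid (cis-fused lactone–tetrahydropyran), via C6 radical 18 (not isolated)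
Conditions: Mn(OAc)3·2H2O (2.5 equiv), KOAc, degassed AcOH, 25 °C, 0.01 M
Reagents that add atoms: none
Why: Mn(OAc)3 (trivalent manganese) oxidises the enolised malonic acid to the C11 malonyl radical, which adds 6-exo-trig to C7 of the Z alkene to give radical 18; a second equivalent of Mn(OAc)3 then oxidises the C6 radical with participation of a neighbouring carboxyl group and closes the γ-lactone (C12(=O)–O–C6) in a 5-exo mode. The closest known reaction type is the Mn(OAc)3-mediated carbolactonisation of alkenes with malonic acids and the oxidative free-radical cyclisation/lactonisation of unsaturated malonates. The tetrahydropyran (O9–C13–C11–C7–C8–C9) closes through a chair transition state in which the C9 acetyl group, the C8 silyloxy group and the alkene are all equatorial, and allylic 1,3-strain of the Z alkene keeps H8 in the alkene plane, so C11 is delivered to the face of C7 anti to O8; this fixes C7 relative to C8 and C9. C6 is set in the lactonisation, where the 2-methylallyl chain should take the exo position trans to C8, the usual trans outcome for β,γ-disubstituted lactones from 1,2-disubstituted alkenes; the C11 stereocentre is temporary and either epimer converges in step 14. The step needs 6-exo rather than 7-endo attack and no reaction at the 1,1-disubstituted alkene or the ketone: the short O9–C13 tether reaches C7 in a strain-free ring, the remote alkene cannot be reached intramolecularly and high dilution suppresses bimolecular addition, and simple ketones are not enolised by Mn(OAc)3 at 25 °C.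

Step 11
Reactants: 19 cis-fused lactone–tetrahydropyran keto acid; 20 (but-3-en-1-yl)triphenylphosphonium bromide
Product: 22 6-[(2Z)-hexa-2,5-dien-2-yl]-7-[(tert-butyldimethylsilyl)oxy]-1-(2-methylprop-2-en-1-yl)-3-oxohexahydro-1H-furo[3,4-c]pyran-3a-carboxylic acid, via phosphorus ylide 21 (not isolated)
Conditions: 20, NaN(SiMe3)2 (excess), THF, −78 °C to 25 °C; then aq. HCl to pH 3
Reagents that add atoms: none
Why: Wittig olefination of the α-alkoxy methyl ketone by a non-stabilised ylide, a substrate class known to favour the trisubstituted Z alkene (new chain cis to the oxygen-bearing carbon, here C2 cis to C9); the quaternary C11 carboxylate has no α-hydrogen, so the tetrahydropyran cannot open under the basic conditions.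

Step 12
Reactants: 22 triene acid
Product: 23 6-[(2Z)-hexa-2,5-dien-2-yl]-7-[(tert-butyldimethylsilyl)oxy]-1-(2-methylprop-2-en-1-yl)tetrahydro-1H-furo[3,4-c]pyran-3(4H)-one
Conditions: toluene, 110 °C
Reagents that add atoms: none
Why: thermal decarboxylation of the malonic-type acid through the cyclic six-membered transition state gives the α-H lactone; the new C11–H centre is temporary and either epimer is usable.

Step 13
Reactants: 23 triene lactone
Product: 24 tricyclic lactone (10-membered 1(10)Z,3Z-diene; O9 bonded to C13 as a tetrahydropyran; H on C11; silyl ether on O8)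
Conditions: second-generation Grubbs catalyst (10 mol%), 1,4-benzoquinone (20 mol%), toluene, 80 °C, 1 mM
Reagents that add atoms: none
Why: ring-closing metathesis between the monosubstituted alkene (C3) and the 1,1-disubstituted alkene (C4) closes the carbocycle at C3=C4, where the cis (Z) alkene is the less strained one in a cyclodeca-1,4-diene; the trisubstituted C1=C10 alkene does not take part and the methylene lactone is still masked.

Step 14
Reactants: 24 tricyclic lactone
Product: 26 9-hydroxy-8-silyloxy α-methylene lactone (target lacking the C9 acyl group, silyl ether on O8), via lithium alkoxide 25 (not isolated)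
Conditions: LiN(SiMe3)2, THF, −78 °C to −30 °C; AcOH, −78 °C
Reagents that add atoms: none
Why: E1cB (retro-oxa-Michael) opening: the C11 lactone enolate expels the β-alkoxide O9, which the half-chair six-membered ring allows stereoelectronically; this releases the methylene lactone and the C9 hydroxyl together and erases the C11 stereocentre, and the cold acidic quench limits silyl migration and translactonisation.

Step 15
Reactants: 27 angelic acid ((2Z)-2-methylbut-2-enoic acid)
Product: 28 (2Z)-2-methylbut-2-en-1-ol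
Conditions: LiAlH4, Et2O, 0 °C
Reagents that add atoms: none
Why: hydride reduction of the acid to the allylic alcohol should retain the Z geometry at 0 °C.

Step 16
Reactants: 28 (2Z)-2-methylbut-2-en-1-ol
Product: 29 [(2S,3R)-2,3-dimethyloxiran-2-yl]methanol
Conditions: Ti(OiPr)4, L-(+)-diethyl tartrate, tBuOOH, 4 Å molecular sieves, CH2Cl2, −20 °C
Reagents that add atoms: tert-butyl hydroperoxide CC(C)(C)OO
Why: Sharpless asymmetric epoxidation, in which the L-(+)-tartrate catalyst should deliver oxygen to the alkene face that gives the (2S,3R) epoxy alcohol (both epoxide stereocentres set by catalysis, cis methyl/CH2OH relation kept from the Z alkene).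

Step 17
Reactants: 29 [(2S,3R)-2,3-dimethyloxiran-2-yl]methanol
Product: 30 (2R,3R)-2,3-dimethyloxirane-2-carboxylic acid
Conditions: RuCl3·xH2O (cat.), NaIO4, CCl4/MeCN/H2O, 25 °C
Reagents that add atoms: sodium periodate [Na+].[O-]I(=O)(=O)=O; water O
Why: RuO4 generated catalytically oxidises the primary alcohol to the acid without opening the epoxide; the descriptor at C2 changes only through CIP priorities.

Step 18
Reactants: 26 9-hydroxy-8-silyloxy α-methylene lactone; 30 (2R,3R)-2,3-dimethyloxirane-2-carboxylic acid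
Product: 32 8-O-(tert-butyldimethylsilyl) ether of the target, via mixed anhydride 31 (not isolated)
Conditions: 30, 2,4,6-trichlorobenzoyl chloride, Et3N, THF, 25 °C; then 26, DMAP, toluene, 25 °C
Reagents that add atoms: none
Why: Yamaguchi esterification, in which DMAP-mediated acyl transfer from the mixed anhydride acylates the hindered secondary C9 hydroxyl without touching any stereocentre.

Step 19
Reactants: 32 8-O-(tert-butyldimethylsilyl) ether of the target
Product: 33 target, (3aR,4S,5R,6Z,9Z,11aR)-4-hydroxy-6,10-dimethyl-3-methylidene-2-oxo-2,3,3a,4,5,8,11,11a-octahydrocyclodeca[b]furan-5-yl (2R,3R)-2,3-dimethyloxirane-2-carboxylate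
Conditions: HF·pyridine, pyridine, THF, 0 °C to 25 °C
Reagents that add atoms: none
Why: buffered fluoride cleavage of the silyl ether should leave the epoxy ester, the methylene lactone and the skipped diene intact.

**Compound list**

1 | 4-bromo-2-methylbut-1-ene | C=C(C)CCBr | starting material
2 | triphenylphosphine | c1ccc(cc1)P(c1ccccc1)c1ccccc1 | starting material
3 | (3-methylbut-3-en-1-yl)triphenylphosphonium bromide | C=C(C)CC[P+](c1ccccc1)(c1ccccc1)c1ccccc1.[Br-] | intermediate
4 | (R)-2,2-dimethyl-1,3-dioxolane-4-carbaldehyde ((R)-glyceraldehyde acetonide) | CC1(C)OC[C@@H](O1)C=O | starting material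
5 | (3-methylbut-3-en-1-ylidene)triphenylphosphorane | C=C(C)CC=P(c1ccccc1)(c1ccccc1)c1ccccc1 | intermediate
6 | (4S)-2,2-dimethyl-4-[(1Z)-4-methylpenta-1,4-dien-1-yl]-1,3-dioxolane | CC1(C)OC[C@@H](O1)/C=C\CC(C)=C | intermediate
7 | (2S,3Z)-6-methylhepta-3,6-diene-1,2-diol | OC[C@@H](O)/C=C\CC(C)=C | intermediate
8 | (2S,3Z)-1,2-bis[(tert-butyldimethylsilyl)oxy]-6-methylhepta-3,6-diene | CC(C)(C)[Si](C)(C)OC[C@@H](O[Si](C)(C)C(C)(C)C)/C=C\CC(C)=C | intermediate
9 | (2S,3Z)-2-[(tert-butyldimethylsilyl)oxy]-6-methylhepta-3,6-dien-1-ol | OC[C@@H](O[Si](C)(C)C(C)(C)C)/C=C\CC(C)=C | intermediate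
10 | (2S,3Z)-2-[(tert-butyldimethylsilyl)oxy]-6-methylhepta-3,6-dienal | O=C[C@@H](O[Si](C)(C)C(C)(C)C)/C=C\CC(C)=C | intermediate
11 | ethyl vinyl ether | C=COCC | starting material
12 | 1-ethoxyvinyllithium | [Li]C(=C)OCC | intermediate
13 | (3S,4S,5Z)-4-[(tert-butyldimethylsilyl)oxy]-2-ethoxy-8-methylnona-1,5,8-trien-3-ol (C8/C9 anti) | C=C(OCC)[C@@H](O)[C@@H](O[Si](C)(C)C(C)(C)C)/C=C\CC(C)=C | intermediate
14 | diethyl methylenemalonate (diethyl 2-methylidenepropanedioate) | C=C(C(=O)OCC)C(=O)OCC | starting material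
15 | diethyl 2-({[(3S,4S,5Z)-4-[(tert-butyldimethylsilyl)oxy]-2-ethoxy-8-methylnona-1,5,8-trien-3-yl]oxy}methyl)propanedioate | C=C(OCC)[C@@H](OCC(C(=O)OCC)C(=O)OCC)[C@@H](O[Si](C)(C)C(C)(C)C)/C=C\CC(C)=C | intermediate
16 | dilithium 2-({[(3S,4S,5Z)-4-[(tert-butyldimethylsilyl)oxy]-2-ethoxy-8-methylnona-1,5,8-trien-3-yl]oxy}methyl)propanedioate | C=C(OCC)[C@@H](OCC(C(=O)[O-])C(=O)[O-])[C@@H](O[Si](C)(C)C(C)(C)C)/C=C\CC(C)=C.[Li+].[Li+] | intermediate
17 | 2-({[(3S,4S,5Z)-4-[(tert-butyldimethylsilyl)oxy]-8-methyl-2-oxonona-5,8-dien-3-yl]oxy}methyl)propanedioic acid | CC(=O)[C@@H](OCC(C(=O)O)C(=O)O)[C@@H](O[Si](C)(C)C(C)(C)C)/C=C\CC(C)=C | intermediate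
18 | 1-[6-acetyl-5-(tert-butyldimethylsilyloxy)-3,3-dicarboxytetrahydro-2H-pyran-4-yl]-3-methylbut-3-en-1-yl radical (pyran substituents at C4, C5, C6 all equatorial) | CC(=O)[C@H]1OCC(C(=O)O)(C(=O)O)[C@@H]([CH]CC(C)=C)[C@@H]1O[Si](C)(C)C(C)(C)C | intermediate
19 | 6-acetyl-7-[(tert-butyldimethylsilyl)oxy]-1-(2-methylprop-2-en-1-yl)-3-oxohexahydro-1H-furo[3,4-c]pyran-3a-carboxylic acid (pyran C6, C7, C7a substituents equatorial; lactone cis-fused; C1 side chain trans to C7; in germacranolide terms C9 acetyl, C8 OTBS, C7, C6, C11 CO2H) | CC(=O)[C@H]1OC[C@@]2(C(=O)O)C(=O)O[C@H](CC(C)=C)[C@H]2[C@@H]1O[Si](C)(C)C(C)(C)C | intermediate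
20 | (but-3-en-1-yl)triphenylphosphonium bromide | C=CCC[P+](c1ccccc1)(c1ccccc1)c1ccccc1.[Br-] | starting material
21 | (but-3-en-1-ylidene)triphenylphosphorane | C=CCC=P(c1ccccc1)(c1ccccc1)c1ccccc1 | intermediate
22 | 6-[(2Z)-hexa-2,5-dien-2-yl]-7-[(tert-butyldimethylsilyl)oxy]-1-(2-methylprop-2-en-1-yl)-3-oxohexahydro-1H-furo[3,4-c]pyran-3a-carboxylic acid (configuration as in 19) | C=CC/C=C(/C)[C@H]1OC[C@@]2(C(=O)O)C(=O)O[C@H](CC(C)=C)[C@H]2[C@@H]1O[Si](C)(C)C(C)(C)C | intermediate
23 | 6-[(2Z)-hexa-2,5-dien-2-yl]-7-[(tert-butyldimethylsilyl)oxy]-1-(2-methylprop-2-en-1-yl)tetrahydro-1H-furo[3,4-c]pyran-3(4H)-one (cis-fused, other centres as in 19) | C=CC/C=C(/C)[C@H]1OC[C@H]2C(=O)O[C@H](CC(C)=C)[C@H]2[C@@H]1O[Si](C)(C)C(C)(C)C | intermediate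
24 | tricyclic lactone: 1(10)Z,3Z-cyclodecadiene fused to the 6,12-lactone and bridged by the O9–C13 tetrahydropyran, H on C11, tert-butyldimethylsilyl ether on O8, target configuration at C6–C9 | O=C1O[C@@H]2C/C(C)=C\C/C=C(/C)[C@H]3OC[C@@H]1[C@@H]2[C@@H]3O[Si](C)(C)C(C)(C)C | intermediate
25 | lithium C9-alkoxide of 26 | C=C1C(=O)O[C@@H]2C/C(C)=C\C/C=C(/C)[C@@H]([O-])[C@@H](O[Si](C)(C)C(C)(C)C)[C@@H]12.[Li+] | intermediate
26 | 9-hydroxy-8-[(tert-butyldimethylsilyl)oxy] α-methylene lactone (target without the C9 acyl group, silyl ether on O8) | C=C1C(=O)O[C@@H]2C/C(C)=C\C/C=C(/C)[C@@H](O)[C@@H](O[Si](C)(C)C(C)(C)C)[C@@H]12 | intermediate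
27 | angelic acid, (2Z)-2-methylbut-2-enoic acid | C/C=C(/C)C(=O)O | starting material
28 | (2Z)-2-methylbut-2-en-1-ol | C/C=C(/C)CO | intermediate
29 | [(2S,3R)-2,3-dimethyloxiran-2-yl]methanol | OC[C@]1(C)O[C@@H]1C | intermediate
30 | (2R,3R)-2,3-dimethyloxirane-2-carboxylic acid (epoxyangelic acid) | OC(=O)[C@]1(C)O[C@@H]1C | intermediate
31 | (2R,3R)-2,3-dimethyloxirane-2-carboxylic 2,4,6-trichlorobenzoic anhydride | O=C(OC(=O)[C@]1(C)O[C@@H]1C)c1c(Cl)cc(Cl)cc1Cl | intermediate
32 | 8-O-(tert-butyldimethylsilyl) ether of the target | C=C1C(=O)O[C@@H]2C/C(C)=C\C/C=C(/C)[C@@H](OC(=O)[C@]3(C)O[C@@H]3C)[C@@H](O[Si](C)(C)C(C)(C)C)[C@@H]12 | intermediate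
33 | (3aR,4S,5R,6Z,9Z,11aR)-4-hydroxy-6,10-dimethyl-3-methylidene-2-oxo-2,3,3a,4,5,8,11,11a-octahydrocyclodeca[b]furan-5-yl (2R,3R)-2,3-dimethyloxirane-2-carboxylate | C=C1C(=O)O[C@@H]2C/C(C)=C\C/C=C(/C)[C@@H](OC(=O)[C@]3(C)O[C@@H]3C)[C@@H](O)[C@@H]12 | target

**Step count and risks**

Total step count: 19. Longest linear sequence: 16 steps (steps 1–14, 18, 19); steps 15–17 form the side branch.

Risk 1, step 13. The ring-closing metathesis may fail to close the 10-membered ring across the rigid lactone–tetrahydropyran core: intermolecular metathesis (oligomers), slow engagement of the 1,1-disubstituted alkene, or alkene migration in the skipped diene. Fallback, from 23 back to 32: the tetrahydropyran is opened first so that the ring is closed on a conformationally free lactone with the methylene group masked as a sulfide. Treatment of 23 with LiN(SiMe3)2 as in step 14 gives the hydroxy methylene lactone diene F1. Conjugate addition of thiophenol (Et3N, CH2Cl2) gives the sulfide F2. Yamaguchi esterification with 30 gives the ester F3. Ring-closing metathesis with the second-generation Grubbs catalyst gives the macrocyclic sulfide F4. NaIO4 oxidation gives the sulfoxide F5, and thermal syn-elimination (toluene, 110 °C) restores the methylene lactone and gives 32.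

Risk 2, step 10. The radical may close 7-endo or abstract the C8 hydrogen (1,5-hydrogen transfer), the oxidative lactonisation may show poor trans control at C6, or the silyl ether may be partly lost in acetic acid. Fallback, from 15 back to 19: the two bonds are formed in separate known steps, atom-transfer radical cyclisation and then ionic lactonisation. Mild acid hydrolysis of the enol ether of 15 (oxalic acid, wet THF) gives the keto diester F6. NaH then N-iodosuccinimide gives the iodomalonate F7. Iodine-atom-transfer cyclisation ((Bu3Sn)2 cat., visible light, benzene, 80 °C) through the same all-equatorial chair gives the tetrahydropyranyl iodide F8. AgOTf-promoted lactonisation with loss of one ethyl group, which should funnel both C6 iodide epimers to the trans lactone, gives the lactone ester F9. LiOH hydrolysis and acidification (relactonisation) give 19.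

Risk 3, step 14. At the lithium alkoxide stage the silyl group may migrate from O8 to O9, the alkoxide may attack the lactone carbonyl (translactonisation) or re-add to C13. Fallback, from 24 back to 33: the silyl ether is exchanged for a non-migrating ether before the ring is opened. HF·pyridine on 24 gives the alcohol F10. 4-Methoxybenzyl trichloroacetimidate with catalytic camphorsulfonic acid gives the 4-methoxybenzyl ether F11. Ring opening with LiN(SiMe3)2 as in step 14 gives the alcohol F12. Yamaguchi esterification with 30 gives the ester F13. DDQ in wet CH2Cl2 at 0 °C removes the 4-methoxybenzyl group and gives 33.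

Further compounds
F1 | step 13 | ring-opened 23: 9-hydroxy-8-silyloxy α-methylene lactone bearing the (2Z)-hexa-2,5-dien-2-yl and 2-methylallyl arms | C=CC/C=C(/C)[C@@H](O)[C@@H](O[Si](C)(C)C(C)(C)C)[C@H]1C(=C)C(=O)O[C@@H]1CC(C)=C
F2 | step 13 | thiophenol adduct of F1 (C13–SPh, C11 epimers) | C=CC/C=C(/C)[C@@H](O)[C@@H](O[Si](C)(C)C(C)(C)C)[C@H]1C(CSc2ccccc2)C(=O)O[C@@H]1CC(C)=C
F3 | step 13 | (2R,3R)-epoxyangelate ester of F2 at O9 | C=CC/C=C(/C)[C@@H](OC(=O)[C@]2(C)O[C@@H]2C)[C@@H](O[Si](C)(C)C(C)(C)C)[C@H]1C(CSc2ccccc2)C(=O)O[C@@H]1CC(C)=C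
F4 | step 13 | macrocyclic sulfide (32 with H on C11 and CH2SPh in place of the methylene group) | O=C1O[C@@H]2C/C(C)=C\C/C=C(/C)[C@@H](OC(=O)[C@]3(C)O[C@@H]3C)[C@@H](O[Si](C)(C)C(C)(C)C)[C@H]2C1CSc1ccccc1
F5 | step 13 | sulfoxide of F4 | O=C1O[C@@H]2C/C(C)=C\C/C=C(/C)[C@@H](OC(=O)[C@]3(C)O[C@@H]3C)[C@@H](O[Si](C)(C)C(C)(C)C)[C@H]2C1CS(=O)c1ccccc1
F6 | step 10 | diethyl 2-({[(3S,4S,5Z)-4-[(tert-butyldimethylsilyl)oxy]-8-methyl-2-oxonona-5,8-dien-3-yl]oxy}methyl)propanedioate | CC(=O)[C@@H](OCC(C(=O)OCC)C(=O)OCC)[C@@H](O[Si](C)(C)C(C)(C)C)/C=C\CC(C)=C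
F7 | step 10 | 2-iodo derivative of F6 (iodomalonate) | CC(=O)[C@@H](OCC(I)(C(=O)OCC)C(=O)OCC)[C@@H](O[Si](C)(C)C(C)(C)C)/C=C\CC(C)=C
F8 | step 10 | diethyl 6-acetyl-5-[(tert-butyldimethylsilyl)oxy]-4-(1-iodo-3-methylbut-3-en-1-yl)tetrahydro-2H-pyran-3,3-dicarboxylate (C6 iodide epimers) | CC(=O)[C@H]1OCC(C(=O)OCC)(C(=O)OCC)[C@@H](C(I)CC(C)=C)[C@@H]1O[Si](C)(C)C(C)(C)C
F9 | step 10 | ethyl ester of 19 | CC(=O)[C@H]1OC[C@@]2(C(=O)OCC)C(=O)O[C@H](CC(C)=C)[C@H]2[C@@H]1O[Si](C)(C)C(C)(C)C
F10 | step 14 | 24 with free C8 hydroxyl | O=C1O[C@@H]2C/C(C)=C\C/C=C(/C)[C@H]3OC[C@@H]1[C@@H]2[C@@H]3O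
F11 | step 14 | 8-O-(4-methoxybenzyl) ether of F10 | O=C1O[C@@H]2C/C(C)=C\C/C=C(/C)[C@H]3OC[C@@H]1[C@@H]2[C@@H]3OCc1ccc(OC)cc1
F12 | step 14 | 9-hydroxy-8-(4-methoxybenzyloxy) α-methylene lactone | C=C1C(=O)O[C@@H]2C/C(C)=C\C/C=C(/C)[C@@H](O)[C@@H](OCc3ccc(OC)cc3)[C@@H]12
F13 | step 14 | 8-O-(4-methoxybenzyl) ether of the target | C=C1C(=O)O[C@@H]2C/C(C)=C\C/C=C(/C)[C@@H](OC(=O)[C@]3(C)O[C@@H]3C)[C@@H](OCc3ccc(OC)cc3)[C@@H]12
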